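Ring C of moracin Q is a resorcinol: its hydroxylated carbons C3' and C5' lie meta to one another on either side of C1', the carbon joined to C2 of the benzofuran (rings A and B). A 5-substituted cyclohexane-1,3-dione has the same oxygen pattern and becomes that arene by loss of one H2. The route therefore finishes rings A and B first and arrives at an (E)-4-(benzofuran-2-yl)but-3-en-2-one whose β-carbon is the future C1', with the C4 side-chain ketone masked as a dioxolane and the C6 phenol as a benzyl ether. A single Michael–Claisen annulation with dimethyl malonate then forms C1'–C2' and C3'–C4' and installs both ring C oxygens as carbonyls.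

Key step: step 11

Remark: moracin Q has no stereocentre; the stereocentres of 11, 12, 20, 21 and 22 are transient, these compounds are racemic, and the SMILES of 21 and 22 show one enantiomer of the trans pair.

Step 1
Reactants: 1 2,4,5-trihydroxybenzaldehyde
Product: 2 4-(benzyloxy)-2,5-dihydroxybenzaldehyde
Conditions: BnBr, NaHCO3, KI (cat.), DMF, 40 °C, N2
Reagents that add atoms: benzyl bromide, BrCc1ccccc1
Why: Williamson etherification under bicarbonate should alkylate only the 4-OH, which is para to the formyl group and hence the most acidic phenol and is not held in the hydrogen bond that ties up the 2-OH, the same preference that 2,4- and 3,4-dihydroxybenzaldehydes show.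

Step 2
Reactants: 2 4-(benzyloxy)-2,5-dihydroxybenzaldehyde; 3 3-chloro-3-methylbut-1-yne
Product: 4 4-(benzyloxy)-2-hydroxy-5-[(2-methylbut-3-yn-2-yl)oxy]benzaldehyde
Conditions: K2CO3, KI (cat.), CuI (cat.), acetone, reflux
Reagents that add atoms: none
Why: Copper-catalysed etherification of a phenol by a tertiary propargylic chloride should occur at the 5-OH, because the 2-OH is chelated to the formyl oxygen and its phenoxide is delocalised into the carbonyl and much less nucleophilic.

Step 3
Reactants: 4 4-(benzyloxy)-2-hydroxy-5-[(2-methylbut-3-yn-2-yl)oxy]benzaldehyde; 5 ethyl bromoacetate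
Product: 7 ethyl 6-(benzyloxy)-5-[(2-methylbut-3-yn-2-yl)oxy]-1-benzofuran-2-carboxylate, via aryloxyacetate 6 (not isolated)
Conditions: K2CO3, DMF, rt then 90 °C
Reagents that add atoms: none
Why: O-Alkylation of the remaining salicylaldehyde hydroxyl, followed in the same flask by intramolecular aldol condensation of the ester enolate on the formyl group and dehydration (Rap–Stoermer-type benzofuran annulation), should close the furan ring, and 90 °C is well below the temperature at which an aryl propargyl ether undergoes its own sigmatropic shift.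

Step 4
Reactants: 7 ethyl 6-(benzyloxy)-5-[(2-methylbut-3-yn-2-yl)oxy]-1-benzofuran-2-carboxylate
Product: 8 ethyl 6-(benzyloxy)-5-[(2-methylbut-3-en-2-yl)oxy]-1-benzofuran-2-carboxylate
Conditions: H2 (1 atm), Pd/CaCO3 poisoned with Pb(OAc)2 (Lindlar catalyst), quinoline, EtOAc, rt
Reagents that add atoms: none
Why: Lindlar semi-hydrogenation reduces the terminal alkyne to the vinyl group and stops there, the lead-poisoned catalyst leaving the benzyl ether and the benzofuran C2–C3 bond untouched.

Step 5
Reactants: 8 ethyl 6-(benzyloxy)-5-[(2-methylbut-3-en-2-yl)oxy]-1-benzofuran-2-carboxylate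
Product: 10 ethyl 6-(benzyloxy)-5-methoxy-4-(3-methylbut-2-en-1-yl)-1-benzofuran-2-carboxylate, via prenylphenol 9 (not isolated)
Conditions: DMF, 130 °C; then K2CO3, MeI, rt
Reagents that add atoms: iodomethane, CI
Why: The aromatic Claisen rearrangement of the 1,1-dimethylallyl ether ([3,3] shift with allyl inversion) should deliver a prenyl group to C4, the only ortho position that carries hydrogen since C6 holds the benzyloxy group, and the oxidation-prone phenol is trapped at once by Williamson methylation, which faces no selectivity question because it is the only free hydroxyl.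

Step 6
Reactants: 10 ethyl 6-(benzyloxy)-5-methoxy-4-(3-methylbut-2-en-1-yl)-1-benzofuran-2-carboxylate
Product: 12 ethyl 6-(benzyloxy)-4-(2-hydroxy-3-methylbutyl)-5-methoxy-1-benzofuran-2-carboxylate (racemic), via alkylborane 11 (not isolated)
Conditions: BH3·THF, THF, 0 °C; then NaBO3·4H2O, H2O, rt
Reagents that add atoms: sodium perborate, [Na+].[O-]OB=O
Why: Hydroboration–oxidation puts boron and then hydroxyl on the less substituted alkene carbon (anti-Markovnikov), giving the 2-hydroxy-3-methylbutyl chain as a racemate whose stereocentre is erased in step 7, while borane at 0 °C and neutral perborate should spare the conjugated ethyl ester.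

Step 7
Reactants: 12 ethyl 6-(benzyloxy)-4-(2-hydroxy-3-methylbutyl)-5-methoxy-1-benzofuran-2-carboxylate (racemic)
Product: 13 ethyl 6-(benzyloxy)-5-methoxy-4-(3-methyl-2-oxobutyl)-1-benzofuran-2-carboxylate
Conditions: Dess–Martin periodinane, CH2Cl2, rt
Reagents that add atoms: none
Why: Dess–Martin oxidation converts the secondary alcohol into the ketone under neutral conditions that the benzyl ether, the ester and the electron-rich benzofuran tolerate.

Step 8
Reactants: 13 ethyl 6-(benzyloxy)-5-methoxy-4-(3-methyl-2-oxobutyl)-1-benzofuran-2-carboxylate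
Product: 14 ethyl 6-(benzyloxy)-5-methoxy-4-{[2-(propan-2-yl)-1,3-dioxolan-2-yl]methyl}-1-benzofuran-2-carboxylate
Conditions: TMSOCH2CH2OTMS, TMSOTf (cat.), CH2Cl2, −78 to −20 °C; pyridine quench
Reagents that add atoms: 1,2-bis(trimethylsilyloxy)ethane, C[Si](C)(C)OCCO[Si](C)(C)C
Why: Ketalisation by silyl transfer (TMSOTf-catalysed exchange with the bis-silyl ether of ethylene glycol, driven by formation of hexamethyldisiloxane) works at low temperature on hindered ketones and, unlike glycol in hot acid, cannot transesterify the ethyl ester.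

Step 9
Reactants: 14 ethyl 6-(benzyloxy)-5-methoxy-4-{[2-(propan-2-yl)-1,3-dioxolan-2-yl]methyl}-1-benzofuran-2-carboxylate
Product: 15 [6-(benzyloxy)-5-methoxy-4-{[2-(propan-2-yl)-1,3-dioxolan-2-yl]methyl}-1-benzofuran-2-yl]methanol
Conditions: LiAlH4, THF, 0 °C; aq. NaOH work-up
Reagents that add atoms: none
Why: LiAlH4 reduces the ester to the primary alcohol, and the dioxolane, the benzyl ether and the methyl ether are inert to hydride and to the basic work-up.

Step 10
Reactants: 15 [6-(benzyloxy)-5-methoxy-4-{[2-(propan-2-yl)-1,3-dioxolan-2-yl]methyl}-1-benzofuran-2-yl]methanol; 16 1-(triphenylphosphoranylidene)propan-2-one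
Product: 18 (E)-4-[6-(benzyloxy)-5-methoxy-4-{[2-(propan-2-yl)-1,3-dioxolan-2-yl]methyl}-1-benzofuran-2-yl]but-3-en-2-one, via aldehyde 17 (not isolated)
Conditions: MnO2 (activated), toluene, 80 °C
Reagents that add atoms: none
Why: Tandem oxidation–Wittig olefination, in which MnO2 oxidises only the activated benzofuran-2-ylmethanol to aldehyde 17 and the stabilised ylide 16 intercepts it in the same flask to give the E enone, the geometry following from the reversible, thermodynamically controlled addition of a stabilised ylide, under neutral conditions that keep the dioxolane intact.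

Step 11
Reactants: 18 (E)-4-[6-(benzyloxy)-5-methoxy-4-{[2-(propan-2-yl)-1,3-dioxolan-2-yl]methyl}-1-benzofuran-2-yl]but-3-en-2-one; 19 dimethyl malonate
Product: 21 methyl trans-2-[6-(benzyloxy)-5-methoxy-4-{[2-(propan-2-yl)-1,3-dioxolan-2-yl]methyl}-1-benzofuran-2-yl]-4,6-dioxocyclohexane-1-carboxylate (racemic), via Michael adduct 20 (not isolated)
Conditions: NaOMe, MeOH, reflux; then AcOH, 0 °C
Reagents that add atoms: none
Why: Methoxide deprotonates dimethyl malonate and the soft malonate anion adds in conjugate fashion to the enone carbon that carries the benzofuran (the future C1'), making C1'–C2'; proton transfer then gives the enolate at the terminal methyl of the ketone, which attacks one ester carbonyl of the malonate unit and expels methoxide, making C3'–C4' (Michael addition followed by intramolecular Claisen condensation). The closest known reaction type is the malonate Michael–Claisen annulation of arylidene- and furfurylideneacetones to 5-substituted cyclohexane-1,3-diones. The single ring closes in a 6-(enolendo)-exo-trig mode, the enolate C=C lying inside the new ring and the ester C=O outside it. The C1' stereocentre arises without control (racemic), and the ester-bearing C2' centre, which is epimerisable between two carbonyls, settles trans to the benzofuranyl group with both substituents equatorial under thermodynamic control; both centres are erased in steps 12 and 13. The step needs 1,4- rather than 1,2-addition and a six-membered C-acylation rather than intermolecular condensation, which the reversible alkoxide conditions, the matched methyl ester and methoxide pair and the final irreversible deprotonation of the 1,3-dione provide. In the substrate the dioxolane leaves the enone ketone as the only enolisable carbonyl, and the benzyl ether keeps a C6 phenoxide from pushing electron density into the acceptor.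

Step 12
Reactants: 21 methyl trans-2-[6-(benzyloxy)-5-methoxy-4-{[2-(propan-2-yl)-1,3-dioxolan-2-yl]methyl}-1-benzofuran-2-yl]-4,6-dioxocyclohexane-1-carboxylate (racemic)
Product: 23 5-[6-(benzyloxy)-5-methoxy-4-(3-methyl-2-oxobutyl)-1-benzofuran-2-yl]cyclohexane-1,3-dione, via keto acid 22 (not isolated)
Conditions: NaOH (2 M aq.), THF, 65 °C; then HCl (aq.) to pH 1, 70 °C
Reagents that add atoms: water, O
Why: Saponification gives the β-keto acid, which loses CO2 on warming in acid through the usual cyclic six-membered transition state, and the same aqueous acid hydrolyses the dioxolane to the ketone while the benzyl aryl ether withstands dilute HCl; both ring stereocentres vanish.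

Step 13
Reactants: 23 5-[6-(benzyloxy)-5-methoxy-4-(3-methyl-2-oxobutyl)-1-benzofuran-2-yl]cyclohexane-1,3-dione
Product: 25 moracin Q, via benzyl ether 24 (not isolated)
Conditions: 10% Pd/C, triglyme, 180 °C, Ar; then H2 (1 atm), EtOAc, rt
Reagents that add atoms: none
Why: Pd/C-catalysed dehydrogenation of the enolised cyclohexane-1,3-dione is driven by aromatisation to the resorcinol, the benzyl ether being able to accept part of the hydrogen set free, and hydrogenolysis over the same catalyst under H2 then completes the O-debenzylation without touching the aliphatic ketone or the 2-arylbenzofuran.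

Compound list
1 | 2,4,5-trihydroxybenzaldehyde | O=Cc1cc(O)c(O)cc1O | starting material
2 | 4-(benzyloxy)-2,5-dihydroxybenzaldehyde | O=Cc1cc(O)c(OCc2ccccc2)cc1O | intermediate
3 | 3-chloro-3-methylbut-1-yne | C#CC(C)(C)Cl | starting material
4 | 4-(benzyloxy)-2-hydroxy-5-[(2-methylbut-3-yn-2-yl)oxy]benzaldehyde | O=Cc1cc(OC(C)(C)C#C)c(OCc2ccccc2)cc1O | intermediate
5 | ethyl bromoacetate | CCOC(=O)CBr | starting material
6 | ethyl 2-{5-(benzyloxy)-2-formyl-4-[(2-methylbut-3-yn-2-yl)oxy]phenoxy}acetate (formed in situ) | CCOC(=O)COc1cc(OCc2ccccc2)c(OC(C)(C)C#C)cc1C=O | intermediate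
7 | ethyl 6-(benzyloxy)-5-[(2-methylbut-3-yn-2-yl)oxy]-1-benzofuran-2-carboxylate | CCOC(=O)c1cc2cc(OC(C)(C)C#C)c(OCc3ccccc3)cc2o1 | intermediate
8 | ethyl 6-(benzyloxy)-5-[(2-methylbut-3-en-2-yl)oxy]-1-benzofuran-2-carboxylate | CCOC(=O)c1cc2cc(OC(C)(C)C=C)c(OCc3ccccc3)cc2o1 | intermediate
9 | ethyl 6-(benzyloxy)-5-hydroxy-4-(3-methylbut-2-en-1-yl)-1-benzofuran-2-carboxylate (formed in situ) | CCOC(=O)c1cc2c(CC=C(C)C)c(O)c(OCc3ccccc3)cc2o1 | intermediate
10 | ethyl 6-(benzyloxy)-5-methoxy-4-(3-methylbut-2-en-1-yl)-1-benzofuran-2-carboxylate | CCOC(=O)c1cc2c(CC=C(C)C)c(OC)c(OCc3ccccc3)cc2o1 | intermediate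
11 | ethyl 6-(benzyloxy)-4-(2-boranyl-3-methylbutyl)-5-methoxy-1-benzofuran-2-carboxylate (racemic, drawn as the monoalkylborane, formed in situ) | CCOC(=O)c1cc2c(CC(B)C(C)C)c(OC)c(OCc3ccccc3)cc2o1 | intermediate
12 | ethyl 6-(benzyloxy)-4-(2-hydroxy-3-methylbutyl)-5-methoxy-1-benzofuran-2-carboxylate (racemic) | CCOC(=O)c1cc2c(CC(O)C(C)C)c(OC)c(OCc3ccccc3)cc2o1 | intermediate
13 | ethyl 6-(benzyloxy)-5-methoxy-4-(3-methyl-2-oxobutyl)-1-benzofuran-2-carboxylate | CCOC(=O)c1cc2c(CC(=O)C(C)C)c(OC)c(OCc3ccccc3)cc2o1 | intermediate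
14 | ethyl 6-(benzyloxy)-5-methoxy-4-{[2-(propan-2-yl)-1,3-dioxolan-2-yl]methyl}-1-benzofuran-2-carboxylate | CCOC(=O)c1cc2c(CC3(C(C)C)OCCO3)c(OC)c(OCc3ccccc3)cc2o1 | intermediate
15 | [6-(benzyloxy)-5-methoxy-4-{[2-(propan-2-yl)-1,3-dioxolan-2-yl]methyl}-1-benzofuran-2-yl]methanol | OCc1cc2c(CC3(C(C)C)OCCO3)c(OC)c(OCc3ccccc3)cc2o1 | intermediate
16 | 1-(triphenylphosphoranylidene)propan-2-one | CC(=O)C=P(c1ccccc1)(c1ccccc1)c1ccccc1 | starting material
17 | 6-(benzyloxy)-5-methoxy-4-{[2-(propan-2-yl)-1,3-dioxolan-2-yl]methyl}-1-benzofuran-2-carbaldehyde (formed in situ) | O=Cc1cc2c(CC3(C(C)C)OCCO3)c(OC)c(OCc3ccccc3)cc2o1 | intermediate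
18 | (E)-4-[6-(benzyloxy)-5-methoxy-4-{[2-(propan-2-yl)-1,3-dioxolan-2-yl]methyl}-1-benzofuran-2-yl]but-3-en-2-one | CC(=O)/C=C/c1cc2c(CC3(C(C)C)OCCO3)c(OC)c(OCc3ccccc3)cc2o1 | intermediate
19 | dimethyl malonate | COC(=O)CC(=O)OC | starting material
20 | dimethyl 2-{1-[6-(benzyloxy)-5-methoxy-4-{[2-(propan-2-yl)-1,3-dioxolan-2-yl]methyl}-1-benzofuran-2-yl]-3-oxobutyl}propanedioate (racemic, formed in situ) | COC(=O)C(C(=O)OC)C(CC(C)=O)c1cc2c(CC3(C(C)C)OCCO3)c(OC)c(OCc3ccccc3)cc2o1 | intermediate
21 | methyl trans-2-[6-(benzyloxy)-5-methoxy-4-{[2-(propan-2-yl)-1,3-dioxolan-2-yl]methyl}-1-benzofuran-2-yl]-4,6-dioxocyclohexane-1-carboxylate (racemic, one enantiomer drawn) | COC(=O)[C@@H]1[C@@H](c2cc3c(CC4(C(C)C)OCCO4)c(OC)c(OCc4ccccc4)cc3o2)CC(=O)CC1=O | intermediate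
22 | trans-2-[6-(benzyloxy)-5-methoxy-4-{[2-(propan-2-yl)-1,3-dioxolan-2-yl]methyl}-1-benzofuran-2-yl]-4,6-dioxocyclohexane-1-carboxylic acid (racemic, one enantiomer drawn, formed in situ) | OC(=O)[C@@H]1[C@@H](c2cc3c(CC4(C(C)C)OCCO4)c(OC)c(OCc4ccccc4)cc3o2)CC(=O)CC1=O | intermediate
23 | 5-[6-(benzyloxy)-5-methoxy-4-(3-methyl-2-oxobutyl)-1-benzofuran-2-yl]cyclohexane-1,3-dione | CC(C)C(=O)Cc1c(OC)c(OCc2ccccc2)cc2oc(C3CC(=O)CC(=O)C3)cc12 | intermediate
24 | 5-[6-(benzyloxy)-5-methoxy-4-(3-methyl-2-oxobutyl)-1-benzofuran-2-yl]benzene-1,3-diol (formed in situ) | CC(C)C(=O)Cc1c(OC)c(OCc2ccccc2)cc2oc(-c3cc(O)cc(O)c3)cc12 | intermediate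
25 | moracin Q, 1-[2-(3,5-dihydroxyphenyl)-6-hydroxy-5-methoxy-1-benzofuran-4-yl]-3-methylbutan-2-one | COc1c(O)cc2oc(-c3cc(O)cc(O)c3)cc2c1CC(=O)C(C)C | target

Total step count: 13
Longest linear sequence: 13 steps (1 to 25)

Steps most likely to fail

Step 11 (key step). The conjugate addition is reversible and the enone is attenuated by the electron-rich benzofuran, so the sequence may stall at the open-chain adduct, revert, or lose material to base-induced self-condensation before the Claisen closure. The fallback builds the same ring from the opposite pair of partners and sets out from 15. Tandem oxidation–Wittig olefination (MnO2, ethyl (triphenylphosphoranylidene)acetate, toluene, 80 °C) should give ethyl (E)-3-[6-(benzyloxy)-5-methoxy-4-{[2-(propan-2-yl)-1,3-dioxolan-2-yl]methyl}-1-benzofuran-2-yl]prop-2-enoate F1. Ethyl acetoacetate with NaOEt in refluxing EtOH should then add to F1 in Michael fashion, and the acetoacetate methyl should close onto the acrylate ester by Claisen condensation, to give ethyl trans-2-[6-(benzyloxy)-5-methoxy-4-{[2-(propan-2-yl)-1,3-dioxolan-2-yl]methyl}-1-benzofuran-2-yl]-4,6-dioxocyclohexane-1-carboxylate F2 (racemic). The saponification, decarboxylation and ketal hydrolysis of step 12, applied to F2, return the route to 23.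

Step 13. Hydrogen held on the palladium surface may be transferred back to the dione (disproportionation with loss of one ring oxygen), or dehydrogenation may stay incomplete at a temperature the polyphenol tolerates. The fallback sets out from 23 and replaces the catalytic dehydrogenation by a stoichiometric two-electron oxidation, Hg(OAc)2 and NaOAc in refluxing AcOH (α-mercuration of the enol and loss of the metal, no hydrogen on a metal surface). This should give 24, which is isolated. A separate hydrogenolysis (H2, 10% Pd/C, EtOAc, rt) then returns to 25.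

Step 2. Etherification by the hindered tertiary propargylic chloride may be slow, may lose the chloride by elimination, or may partly alkylate the chelated 2-OH. The fallback sets out from 2 and builds the prenyl group from an allyl group. Allyl bromide with K2CO3 in acetone should give 5-(allyloxy)-4-(benzyloxy)-2-hydroxybenzaldehyde F3. Annulation with ethyl bromoacetate (K2CO3, DMF, 90 °C) should give ethyl 5-(allyloxy)-6-(benzyloxy)-1-benzofuran-2-carboxylate F4. Claisen rearrangement in N,N-diethylaniline at 190 °C should give ethyl 4-allyl-6-(benzyloxy)-5-hydroxy-1-benzofuran-2-carboxylate F5. Methylation (MeI, K2CO3, DMF) should give ethyl 4-allyl-6-(benzyloxy)-5-methoxy-1-benzofuran-2-carboxylate F6. Olefin cross-metathesis of F6 with 2-methylbut-2-ene (second-generation Grubbs catalyst, CH2Cl2, 40 °C) returns to 10.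

Further compounds
F1 | step 11 | ethyl (E)-3-[6-(benzyloxy)-5-methoxy-4-{[2-(propan-2-yl)-1,3-dioxolan-2-yl]methyl}-1-benzofuran-2-yl]prop-2-enoate | CCOC(=O)/C=C/c1cc2c(CC3(C(C)C)OCCO3)c(OC)c(OCc3ccccc3)cc2o1
F2 | step 11 | ethyl trans-2-[6-(benzyloxy)-5-methoxy-4-{[2-(propan-2-yl)-1,3-dioxolan-2-yl]methyl}-1-benzofuran-2-yl]-4,6-dioxocyclohexane-1-carboxylate (racemic, one enantiomer drawn) | CCOC(=O)[C@@H]1[C@@H](c2cc3c(CC4(C(C)C)OCCO4)c(OC)c(OCc4ccccc4)cc3o2)CC(=O)CC1=O
F0 | step 13 | none | none
F3 | step 2 | 5-(allyloxy)-4-(benzyloxy)-2-hydroxybenzaldehyde | O=Cc1cc(OCC=C)c(OCc2ccccc2)cc1O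
F4 | step 2 | ethyl 5-(allyloxy)-6-(benzyloxy)-1-benzofuran-2-carboxylate | CCOC(=O)c1cc2cc(OCC=C)c(OCc3ccccc3)cc2o1
F5 | step 2 | ethyl 4-allyl-6-(benzyloxy)-5-hydroxy-1-benzofuran-2-carboxylate | CCOC(=O)c1cc2c(CC=C)c(O)c(OCc3ccccc3)cc2o1
F6 | step 2 | ethyl 4-allyl-6-(benzyloxy)-5-methoxy-1-benzofuran-2-carboxylate | CCOC(=O)c1cc2c(CC=C)c(OC)c(OCc3ccccc3)cc2o1
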